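**Plan**

1. Retrosynthesis: cut the two aryl–CH bonds at the 6-methylheptane-1,1-diyl bridge, giving two identical 8-acyl-5,7-dihydroxy-2,2-dimethylchromans and 6-methylheptanal. In the chroman, cut C4–C4a and C2–C3 together, giving an O-aryl acetone ketal and a two-carbon partner. Last, cut O1–C2, the O-benzyl group and the aryl–acyl bond, back to phloroglucinol and (R)-2-methylbutanoic acid.
2. Forward: C-acylate phloroglucinol, benzylate the para-OH, put a mixed acetone ketal on the non-chelated ortho-OH, annulate the dihydropyran ring (step 5), strip the helpers, then join two chromans at C6 with the aldehyde.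
3. Enabling feature: in each chroman, O1 sits on C8a next to C4a, an unsubstituted phloroglucinol carbon ortho/para to three oxygens. Once C2 is an oxocarbenium carbon, C4a=C8a–O1(+)=C2 is a cationic 2-oxadiene that takes up a two-carbon alkene across C2 and C4a; the acyl group on C8 blocks the other ortho carbon.
4. The two-carbon partner is phenyl vinyl sulfide as an ethylene equivalent. Its PhS group ends up on C4 and is removed together with the benzyl group in step 6.
5. Stereochemistry: the only stereocentres are the two (R)-α-carbons of the 2-methylbutanoyl groups, both taken from (R)-2-methylbutanoic acid. The bridge CH carries two identical aryl groups and is not a stereocentre.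

Key step: step 5

Remark: (R)-2-methylbutanoic acid, 6-methylheptanal, 2-methoxypropene and phenyl vinyl sulfide are taken as commercial; the sulfur-bearing C4 centre made in the key step forms without control, is deleted one step later, and is left undefined in the SMILES.

**Route**

Step 1
Reactants: 1 (R)-2-methylbutanoic acid
Product: 2 (R)-2-methylbutanoyl chloride
Conditions: (COCl)2 (1.05 equiv), DMF (cat.), CH2Cl2, 0 °C → rt; solution used directly
Reagents that add atoms: oxalyl chloride, ClC(=O)C(=O)Cl
Why: Acid chloride formation through the catalytic chloroiminium (Vilsmeier-type) species; no base is present, so no ketene can form and the α-stereocentre should be retained.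

Step 2
Reactants: 2 (R)-2-methylbutanoyl chloride; 3 phloroglucinol (benzene-1,3,5-triol)
Product: 4 (R)-2-methyl-1-(2,4,6-trihydroxyphenyl)butan-1-one
Conditions: AlCl3 (4 equiv), PhNO2–CH2Cl2, 0 °C → rt; then ice/aq. HCl
Reagents that add atoms: none
Why: Friedel–Crafts C-acylation of the very electron-rich triol, which should stop at the mono-ketone because the acyl group deactivates the ring; the stereocentre comes in with 2 and the low temperature is chosen to suppress enolisation.

Step 3
Reactants: 4 (R)-2-methyl-1-(2,4,6-trihydroxyphenyl)butan-1-one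
Product: 5 (R)-1-[4-(benzyloxy)-2,6-dihydroxyphenyl]-2-methylbutan-1-one
Conditions: BnBr (1.0 equiv), K2CO3 (1.1 equiv), acetone, rt
Reagents that add atoms: benzyl bromide, BrCc1ccccc1
Why: Williamson etherification that should select the para-OH, the most acidic and the only hydroxyl not flanked by the acyl group.

Step 4
Reactants: 5 (R)-1-[4-(benzyloxy)-2,6-dihydroxyphenyl]-2-methylbutan-1-one; 6 2-methoxypropene
Product: 7 (R)-1-[4-(benzyloxy)-2-hydroxy-6-[(2-methoxypropan-2-yl)oxy]phenyl]-2-methylbutan-1-one
Conditions: 6 (2 equiv), PPTS (5 mol%), CH2Cl2, 0 °C; Et3N quench; Et3N-washed silica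
Reagents that add atoms: none
Why: Acid-catalysed Markovnikov addition of a phenol to an enol ether (mixed-ketal formation as in 2-methoxyprop-2-yl ether protection); the ortho-OH that is not held in the hydrogen bond to the carbonyl should react, after which the remaining OH is locked in the chelate and stays free.

Step 5
Reactants: 7 (R)-1-[4-(benzyloxy)-2-hydroxy-6-[(2-methoxypropan-2-yl)oxy]phenyl]-2-methylbutan-1-one; 8 phenyl vinyl sulfide
Product: 11 (2R)-1-[5-(benzyloxy)-7-hydroxy-2,2-dimethyl-4-(phenylsulfanyl)-3,4-dihydro-2H-chromen-8-yl]-2-methylbutan-1-one (both C4 epimers), via oxocarbenium ion 9 (not isolated), via thionium ion 10 (not isolated)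
Conditions: 8 (3 equiv), Tf2NH (10 mol%), 5 Å MS, CH2Cl2 (0.02 M), −78 → −30 °C; Et3N quench
Reagents that add atoms: none
Why: Tf2NH protonates the methoxy oxygen of 7 (the more basic ketal oxygen) and methanol leaves, giving the O-aryl oxocarbenium ion 9, a cationic 2-oxadiene over C4a=C8a–O1=C2 (chroman numbering); phenyl vinyl sulfide adds through its CH2 terminus to C2 (bond C2–C3) to give the sulfur-stabilised thionium ion 10, whose carbon is attacked by ring carbon C4a (bond C4–C4a) with loss of the ring proton, which returns the acid. The closest known reaction type is the oxa-Povarov reaction (Prins addition of an aryl 2-oxadiene oxocarbenium ion to an alkene, then Friedel–Crafts closure), combined with the classical Povarov use of vinyl sulfides as two-carbon partners. The dihydropyran ring closes by 6-exo-trig attack of the arene on the thionium carbon, the C=S bond staying outside the new ring. The new C4 stereocentre has no controlling element, so 11 is expected as two C4 epimers, which is harmless because the C–S bond is cut in step 6; the (R)-α-carbon is not involved and should survive the cold, weakly basic-free medium. The step needs ionisation toward loss of methanol and not of the phenol, closure at a single ring carbon, and protonation of the ketal in preference to the alkene: the first is secured kinetically by the basicity of the methoxy oxygen and by the reversibility of the wrong cleavage, the second because C4a is the only free carbon ortho to O1 (C8 carries the acyl group, whose carbonyl is held away from C2 by its hydrogen bond to the 7-OH) and is ortho/para to three oxygens, the third by the low basicity of a vinyl sulfide next to a ketal or enol ether.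

Step 6
Reactants: 11 (2R)-1-[5-(benzyloxy)-7-hydroxy-2,2-dimethyl-4-(phenylsulfanyl)-3,4-dihydro-2H-chromen-8-yl]-2-methylbutan-1-one
Product: 12 (2R)-1-(5,7-dihydroxy-2,2-dimethyl-3,4-dihydro-2H-chromen-8-yl)-2-methylbutan-1-one
Conditions: Raney Ni (W-2, excess), H2 (1 atm), EtOH, rt → 50 °C
Reagents that add atoms: none
Why: Raney-nickel hydrogenolysis should cleave the benzylic C4–S bond (desulfurisation, which also erases the uncontrolled C4 centre) and the aryl benzyl ether in the same pot, while the hydrogen-bonded, vinylogous-ester-like aryl ketone is expected to resist reduction.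

Step 7
Reactants: 12 (2R)-1-(5,7-dihydroxy-2,2-dimethyl-3,4-dihydro-2H-chromen-8-yl)-2-methylbutan-1-one (2 equiv); 13 6-methylheptanal
Product: 16 6,6'-(6-methylheptane-1,1-diyl)bis{8-[(2R)-2-methylbutanoyl]-2,2-dimethyl-3,4-dihydro-2H-chromene-5,7-diol} (CNP0324275.1), via carbinol 14 (not isolated), via ortho-quinone methide 15 (not isolated)
Conditions: 13 (0.5 equiv relative to 12), p-TsOH·H2O (10 mol%), MeCN, 0 °C → rt
Reagents that add atoms: none
Why: Acid-catalysed hydroxyalkylation then Friedel–Crafts alkylation (Baeyer-type bis-arylation of an aldehyde): C6 of 12, the only free ring carbon and ortho/ortho/para to three oxygens, adds to the aldehyde to give carbinol 14, which loses water to ortho-quinone methide 15 and is captured at C6 of a second molecule of 12; no stereocentre arises at the bridge because the two aryl groups are identical.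

**Compound list**

1 | (R)-2-methylbutanoic acid | CC[C@@H](C)C(=O)O | starting material
2 | (R)-2-methylbutanoyl chloride | CC[C@@H](C)C(=O)Cl | intermediate
3 | phloroglucinol (benzene-1,3,5-triol) | Oc1cc(O)cc(O)c1 | starting material
4 | (R)-2-methyl-1-(2,4,6-trihydroxyphenyl)butan-1-one | CC[C@@H](C)C(=O)c1c(O)cc(O)cc1O | intermediate
5 | (R)-1-[4-(benzyloxy)-2,6-dihydroxyphenyl]-2-methylbutan-1-one | CC[C@@H](C)C(=O)c1c(O)cc(OCc2ccccc2)cc1O | intermediate
6 | 2-methoxypropene | COC(C)=C | starting material
7 | (R)-1-[4-(benzyloxy)-2-hydroxy-6-[(2-methoxypropan-2-yl)oxy]phenyl]-2-methylbutan-1-one | CC[C@@H](C)C(=O)c1c(O)cc(OCc2ccccc2)cc1OC(C)(C)OC | intermediate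
8 | phenyl vinyl sulfide | C=CSc1ccccc1 | starting material
9 | O-aryl oxocarbenium ion from 7 (propan-2-ylidene oxonium on the ortho oxygen), triflimide salt | CC[C@@H](C)C(=O)c1c(O)cc(OCc2ccccc2)cc1[O+]=C(C)C.FC(F)(F)S(=O)(=O)[N-]S(=O)(=O)C(F)(F)F | intermediate (not isolated)
10 | thionium ion, aryl–O–C(CH3)2–CH2–CH=S(+)Ph, triflimide salt | CC[C@@H](C)C(=O)c1c(O)cc(OCc2ccccc2)cc1OC(C)(C)CC=[S+]c1ccccc1.FC(F)(F)S(=O)(=O)[N-]S(=O)(=O)C(F)(F)F | intermediate (not isolated)
11 | (2R)-1-[5-(benzyloxy)-7-hydroxy-2,2-dimethyl-4-(phenylsulfanyl)-3,4-dihydro-2H-chromen-8-yl]-2-methylbutan-1-one, both C4 epimers | CC[C@@H](C)C(=O)c1c(O)cc(OCc3ccccc3)c2c1OC(C)(C)CC2Sc1ccccc1 | intermediate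
12 | (2R)-1-(5,7-dihydroxy-2,2-dimethyl-3,4-dihydro-2H-chromen-8-yl)-2-methylbutan-1-one | CC[C@@H](C)C(=O)c1c(O)cc(O)c2c1OC(C)(C)CC2 | intermediate
13 | 6-methylheptanal | CC(C)CCCCC=O | starting material
14 | (2R)-1-[5,7-dihydroxy-6-(1-hydroxy-6-methylheptyl)-2,2-dimethyl-3,4-dihydro-2H-chromen-8-yl]-2-methylbutan-1-one, carbinol centre undefined | CC[C@@H](C)C(=O)c1c(O)c(C(O)CCCCC(C)C)c(O)c2c1OC(C)(C)CC2 | intermediate (not isolated)
15 | ortho-quinone methide: 7-hydroxy-2,2-dimethyl-8-[(2R)-2-methylbutanoyl]-6-(6-methylheptylidene)-3,4-dihydro-2H-chromen-5(6H)-one | CC[C@@H](C)C(=O)C1=C(O)C(=CCCCCC(C)C)C(=O)C2=C1OC(C)(C)CC2 | intermediate (not isolated)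
16 | 6,6'-(6-methylheptane-1,1-diyl)bis{8-[(2R)-2-methylbutanoyl]-2,2-dimethyl-3,4-dihydro-2H-chromene-5,7-diol} | CC[C@@H](C)C(=O)c1c(O)c(C(CCCCC(C)C)c2c(O)c3c(c(C(=O)[C@H](C)CC)c2O)OC(C)(C)CC3)c(O)c2c1OC(C)(C)CC2 | target

**Count and risks**

Total step count: 7. Longest linear sequence: 7 steps (1 → 16).

Steps most likely to fail:

1. Step 5. The ketal may cleave in the wrong direction (loss of the chelated phenol), after which the 2-methoxyprop-2-yl cation would consume the vinyl sulfide; cationic oligomerisation may also outrun ring closure, because the ortho-acyl group lowers the donor ability of O1 and reaches beyond the ketals and alkenes for which the oxa-Povarov reaction is established. Fallback (from 5, back at 12): alkylation of the free ortho-OH of 5 with 3-chloro-3-methylbut-1-yne (K2CO3, KI, CuI cat., acetone, 60 °C) should give (R)-1-[4-(benzyloxy)-2-hydroxy-6-[(2-methylbut-3-yn-2-yl)oxy]phenyl]-2-methylbutan-1-one F1. Heating in xylene at 140 °C (aryl propargyl Claisen rearrangement, 1,5-hydrogen shift, oxa-6π electrocyclisation) should give (2R)-1-[5-(benzyloxy)-7-hydroxy-2,2-dimethyl-2H-chromen-8-yl]-2-methylbutan-1-one F2. Hydrogenation (H2 1 atm, 10% Pd/C, EtOAc) should saturate C3=C4 and remove the benzyl group to give 12.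

2. Step 4. Addition of the hindered, acidic ortho-phenol to 2-methoxypropene may stall, or the mixed ketal may revert to 5 during isolation. Fallback (from 5, back at 11): Chan–Lam O-alkenylation of 5 with isopropenylboronic acid pinacol ester (Cu(OAc)2, pyridine, 4 Å MS, CH2Cl2, air, rt) should give the stable enol ether (R)-1-[4-(benzyloxy)-2-hydroxy-6-(prop-1-en-2-yloxy)phenyl]-2-methylbutan-1-one F3. Under the conditions of step 5, C-protonation of F3 gives the same oxocarbenium ion 9 and hence 11, without a competing leaving group.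

3. Step 2. Enantiopurity may erode through Lewis-acid-promoted enolisation of the acyl chloride or of the product ketone. Fallback (from 3 and 1, back at 4): phloroglucinol 3 is converted (MOMCl, NaH, DMF, 0 °C) into 1,3,5-tris(methoxymethoxy)benzene F4, and acid 1 (MeONHMe·HCl, EDC·HCl, N-methylmorpholine, CH2Cl2, 0 °C) into the Weinreb amide (R)-N-methoxy-N,2-dimethylbutanamide F5. Directed ortho-lithiation of F4 (n-BuLi, THF, 0 °C) and addition to F5 at −78 °C should give (R)-2-methyl-1-[2,4,6-tris(methoxymethoxy)phenyl]butan-1-one F6 through the stable tetrahedral chelate, and HCl in MeOH at 40 °C should release 4.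

**Further compounds**

F1 | step 5 | (R)-1-[4-(benzyloxy)-2-hydroxy-6-[(2-methylbut-3-yn-2-yl)oxy]phenyl]-2-methylbutan-1-one | CC[C@@H](C)C(=O)c1c(O)cc(OCc2ccccc2)cc1OC(C)(C)C#C
F2 | step 5 | (2R)-1-[5-(benzyloxy)-7-hydroxy-2,2-dimethyl-2H-chromen-8-yl]-2-methylbutan-1-one | CC[C@@H](C)C(=O)c1c(O)cc(OCc3ccccc3)c2c1OC(C)(C)C=C2
F3 | step 4 | (R)-1-[4-(benzyloxy)-2-hydroxy-6-(prop-1-en-2-yloxy)phenyl]-2-methylbutan-1-one | CC[C@@H](C)C(=O)c1c(O)cc(OCc2ccccc2)cc1OC(C)=C
F4 | step 2 | 1,3,5-tris(methoxymethoxy)benzene | COCOc1cc(OCOC)cc(OCOC)c1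
F5 | step 2 | (R)-N-methoxy-N,2-dimethylbutanamide | CC[C@@H](C)C(=O)N(C)OC
F6 | step 2 | (R)-2-methyl-1-[2,4,6-tris(methoxymethoxy)phenyl]butan-1-one | CC[C@@H](C)C(=O)c1c(OCOC)cc(OCOC)cc1OCOC
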